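- The vessel is closed and stirred, and before we charge it again we must choose what to move in the next run: the X against the L, or the stirring time.

L 0.80 M; E 2.50 equiv; D 0.500 equiv; X 0.400 M; time 5.0 d

- conversion of L at 5.0 d
- amount of L.E at 5.0 d, in percent of the L charged

- what has gone from L into another species counts as reacted, even if it can come back
- run time (flask): 5.0 d

    D + E ⇌ D.E (K1 = 0.538 M⁻¹, k1 = 0.0101 M⁻¹ h⁻¹)
    L + X → L.X (k2 = 2.37 M⁻¹ h⁻¹)
    L + E ⇌ L.E (K3 = 7.83 M⁻¹, k3 = 0.123 M⁻¹ h⁻¹)
    L ⇌ G (K4 = 2.35, k4 = 0.375 h⁻¹)

- L + X runs one way, while L goes back out of both L.E and G. By that step, with the rest as charged, L has a half-life of 0.73 h, much shorter than the 5.0 d of this flask, so we count on X, the limiting reagent, taking 0.400 M of L and leaving 50.0% of the charge.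
- That remainder spreads over L, G and L.E, and we take equal weights as the zero of our scale, where L.E holds a third of it. We may use equilibrium weights because the half-life of L.E falling apart, 44.1 h, is shorter than the run.
- In this flask L weighs one, G weighs 2.35, and L.E weighs 7.83 M⁻¹ times the free E, which we take roughly as the charge less the remainder, 1.60 M, setting aside the E that D binds. L.E therefore weighs 12.5, and this gives 78.9% for the holding share, the weight of L.E over the sum of the weights of L, G and L.E.
- Our reckoning for this flask is 39.5% of L.E and a conversion of 96.9%, so we decide to leave the time as it is and to choose the X by the remainder it leaves.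
- The forecast gives a conversion of 96.7% and 39% of L.E, on the ground that “X is the limiting scavenger”, and it puts free E at 1.51 M against our 1.60 M.
- The simulation gives 96.7% and 39.0%, so the forecast stands.

- In this flask, with the rest as charged, L had a half-life of 0.73 h by X, shorter than the 0.077 d of the forward step to G taken alone, and after 0.500 d the step from L and X to L.X had 95% of its turnover up to the asked time behind it. At 5.00 d X stands at 0% and L.X at 50.0%, while L.E makes up 77.9% of the L, G and L.E together, against our holding share of 78.9%, with 76% of the E free.
- In the neighbour flask with 0.48 M of L, where X comes to 0.833 equiv, the same reckoning takes a remainder of 16.7%, free E of 1.12 M and a holding share of 72.4%, which gives 12.1% of L.E. The neighbour flask gives 13.9%, with 2.4% of its X still there.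

All constants are those of an exercise; what happens was integrated by code.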